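# Proposed total synthesis of eryvarin F by folding ring A from an open poly-carbonyl chain

## Analysis of the target

Eryvarin F (17) is a 4H-chromen-4-one (benzo ring A: C4a, C5, C6, C7, C8, C8a; pyranone ring C: O1, C2, C3, C4) whose C3 carries an ether oxygen to ring B, a 2,4-dihydroxyphenyl group (C1' to C6'). Ring A bears a free hydroxyl at C7 flanked by 3-methylbut-2-en-1-yl (prenyl) groups at C6 and C8; only C5 carries hydrogen. There is no stereocentre and no alkene geometry to control, so the whole difficulty is constitutional. The sensitive groups are three:

- the two trisubstituted alkenes next to the C7 phenol (acid closes them to 2,2-dimethylchromans; halogens, peracids and hydrogenation attack them);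
- the 2-unsubstituted pyranone, which nucleophiles open at C2;
- the electron-rich, easily oxidised ring B.

The hard part is the C6/C7/C8 triad. Electrophilic prenylation of a resorcinol nucleus gives mixtures of O- and C-alkylation at competing carbons, and the usual tool for the C3–O–C1' enol ether (α-halogenation of an aryl ketone) does not tolerate prenyl groups. The feature the plan exploits is that ring A is an acylresorcinol: the oxygens at C7 and C8a are 1,3-related, C4a carries the C4 acyl group, and the prenyl groups sit on C6 and C8. These are exactly the carbons that are enolate α-carbons when ring A is unfolded into a poly-β-carbonyl chain. Ring A is therefore not bought as an arene but folded from an open chain, as in the biosynthesis of polyketide aromatics.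

## Retrosynthetic reasoning

**17 ⇐ 16.** The two acetal C–O bonds on the ring B oxygens are cut. Ring B must be masked through the basic steps, and a base-stable acetal that leaves in dilute acid is the smallest such mask. The forward step only has to free two phenols without touching the prenyl groups.

**16 ⇐ 9 + 13 (key disconnection).** Three bonds are cut at once: O1–C2 of ring C, and C5–C6 and C7–C8 of ring A.

- Opening ring C gives the hydroxyaryl enaminone 15.
- In 15 the C7–C8 bond is a Claisen bond between a ketone α-carbon and an ester carbonyl.
- The C5–C6 bond joins a formyl-level carbon to an ester α-carbon; it leads back through the open-chain keto ester 14 to the acyclic bis-enaminone 9 and the C7 ester 13.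

The cut is made here because both prenyl-bearing ring carbons then become sp3 carbons of simple carbonyl compounds. Each new bond joins a natural donor to a natural acceptor, so 13 can enter in one orientation only. The precursor contains neither ring A nor ring C. The forward step has to achieve conjugate addition–elimination, Dieckmann closure, aromatisation and pyranone closure in one operation.

**9 ⇐ 8.** The two exocyclic C=C bonds of 9 are cut. Both added carbons (C5 and C2 of the target) are one-carbon units at the formyl oxidation level and come from the same reagent. The forward reaction must distinguish the three methylene groups of 8: the central one and the aryloxy-activated one are to react, the third (future C8) is not.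

**8 ⇐ 6 + 7.** The C4–C4a bond is cut (crossed Claisen condensation). Ketone 7 delivers C4a, C8a, C8 and the complete C8 prenyl group as one commercial piece. Ester 6 delivers C4, C3, the ether oxygen and ring B.

**6 ⇐ 4 + 5.** The bond between the ether oxygen and C3 is cut (phenoxide alkylation). The dissonant 1,2-relationship between the C3 oxygen and the C4 carbonyl is bought ready-made in 5, so no α-oxidation of a ketone is ever needed.

**4 ⇐ 2 ⇐ 1.** The C1'–O bond is traced to a formyl group (oxygen insertion by aryl migration through formate 3). This turns a cheap 2,4-dioxygenated benzaldehyde into the 1,2,4-trioxygenated ring B with its three oxygens differentiated.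

**13 ⇐ 10 + 11.** The C2–C3 bond of the ester is cut ([3,3]-sigmatropic shift of ketene acetal 12). This gives the second prenyl-bearing unit, which supplies C6, C7 and the C6 prenyl group.

## Alternatives that were turned down

**Alternative 1:** the textbook route.

- Disconnection: the bond from the ether oxygen to C3 and the C2 carbon, on a preformed aromatic ring A.
- Forward key step: C-prenylation of 2,4-dihydroxyacetophenone to A1, bromination to A2, etherification with 4 to A3, aminomethylenation to 15 and closure to 16.
- Reasons for rejection:
  - Prenylation of the resacetophenone nucleus has two nucleophilic carbons and two oxygens to choose from. It gives mixtures, or needs two cycles of ether formation and sigmatropic shift.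
  - Electrophilic bromination of A1 cannot tell the enol from two trisubstituted alkenes and an activated ring.
  - Reversing the order puts the unselective prenylation on the most advanced intermediate, in competition with ring B.
  - Acylation variants of the Friedel–Crafts or Hoesch type need Lewis acids that cyclise ortho-prenylphenols.
- A variant that builds ring A by directed metalation avoids these problems at the price of three successive lithiations; it is kept as the fallback for step 7.

**Alternative 2:** an aryne that takes up C4 and O1 at once.

- Disconnection: C4–C4a and C8a–O1.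
- Forward key step: the aryne A5 (from silyl triflate A4 and CsF) inserts into the C–O bond of acid A6 (saponified 6). This should give the ortho-hydroxyaryl ketone A7, which is then aminomethylenated and cyclised.
- Reasons for rejection:
  - The oxygen must add to C8a, the aryne carbon beside the C8 prenyl group. The carboxylate oxygen is expected to add to the less hindered terminus.
  - It is also expected to add so that the aryl anion develops nearer the inductively withdrawing C7 oxygen. Both effects send the oxygen to C4a and the acyl group to C8a, giving regioisomer A8.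
  - No group beside the triple bond can reverse this, because the other neighbour, C5, must end as C–H.
  - A4 itself needs the aromatic prenylations of alternative 1 plus silylation and triflation, so the precursor costs more than the step wins.

**Alternative 3:** late-stage union at the C1'–O bond.

- Disconnection: the aryl–oxygen bond of the C3 ether.
- Forward key step: oxidative Chan–Lam coupling of chromonol A9 with boronic acid A10, mediated by Cu(OAc)2, to give 16.
- Reasons for rejection:
  - It forms one bond only and leaves ring A with its two prenyl groups unsolved.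
  - The 3-hydroxy-4-keto unit of A9 is a strong bidentate chelator for divalent copper, and the C7 hydroxyl competes as a second nucleophile.
  - The electron-rich, ortho-alkoxy boronic acid A10 is prone to protodeboronation.
  - An Ullmann variant would need base at high temperature, which opens 2-unsubstituted chromones.

Key step: step 7

## Route

Remark: the push–pull C=C bonds of 9, 14 and 15 equilibrate and end as ring bonds, so their geometry is left undefined. The stereocentre of 14 is racemic and transient.

Step 1
Reactants: 1 2,4-dihydroxybenzaldehyde
Product: 2 2,4-bis(methoxymethoxy)benzaldehyde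
Conditions: MOMCl, K2CO3, acetone, reflux
Reagents that add atoms: chloromethyl methyl ether (MOMCl), COCCl
Why: Double O-alkylation of the phenoxides by the chloromethyl ether (Williamson-type acetal formation); carbonate at reflux also alkylates the hydrogen-bonded 2-hydroxyl. The acetals survive every basic step that follows and leave together in step 8.

Step 2
Reactants: 2 2,4-bis(methoxymethoxy)benzaldehyde
Product: 4 2,4-bis(methoxymethoxy)phenol, via aryl formate 3 (not isolated)
Conditions: mCPBA, CH2Cl2, 0 → 25 °C; then K2CO3 (cat.), MeOH, 25 °C
Reagents that add atoms: 3-chloroperbenzoic acid (mCPBA), OOC(=O)c1cccc(Cl)c1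
Why: Baeyer–Villiger (Dakin-type) oxidation: in the peracid adduct the electron-rich dialkoxyphenyl group migrates to oxygen in preference to hydrogen and gives formate 3, which mild methanolysis cleaves to 4. This sets the 1,2,4-oxygen pattern of ring B with the future ether oxygen as the only free hydroxyl.

Step 3
Reactants: 4 2,4-bis(methoxymethoxy)phenol, 5 methyl bromoacetate
Product: 6 methyl 2-[2,4-bis(methoxymethoxy)phenoxy]acetate
Conditions: K2CO3, acetone, reflux
Reagents that add atoms: none
Why: Williamson ether synthesis (SN2 of the phenoxide on the α-bromo ester). The bond from the ether oxygen to C3 and the 1,2-relationship of this oxygen to the future C4 carbonyl are taken ready-made from 5.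

Step 4
Reactants: 6 methyl 2-[2,4-bis(methoxymethoxy)phenoxy]acetate, 7 6-methylhept-5-en-2-one
Product: 8 1-[2,4-bis(methoxymethoxy)phenoxy]-8-methylnon-7-ene-2,4-dione
Conditions: 7 (2.1 equiv), LiN(i-Pr)2 (2.1 equiv), THF, −78 °C; then 6, −78 → 0 °C; AcOH work-up
Reagents that add atoms: none
Why: Crossed Claisen condensation: LiN(i-Pr)2 deprotonates the methyl group of 7 under kinetic control and this enolate acylates on the ester of 6, which is activated by its α-aryloxy group; the second equivalent of enolate deprotonates the β-diketone and makes the condensation irreversible. Acylation at the methyl group is also the thermodynamic outcome, since only it gives a diketonate with an unsubstituted central carbon.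

Step 5
Reactants: 8 1-[2,4-bis(methoxymethoxy)phenoxy]-8-methylnon-7-ene-2,4-dione
Product: 9 1-(dimethylamino)-4-[(dimethylamino)methylidene]-2-[2,4-bis(methoxymethoxy)phenoxy]-9-methyldeca-1,8-diene-3,5-dione
Conditions: Me2NCH(OMe)2 (2.3 equiv), toluene, 25 °C then 90 °C
Reagents that add atoms: N,N-dimethylformamide dimethyl acetal, COC(OC)N(C)C
Why: Aminomethylenation of active methylene groups by the amide acetal (enaminone formation): the central methylene between the two carbonyls should react at 25 °C and the aryloxy-activated methylene next to C4 at 90 °C, whereas the third methylene (future C8) has no second activating group and should stay free. The two carbons added are C5 and C2 of the target, both at the formyl oxidation level.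

Step 6
Reactants: 10 2-methylbut-3-en-2-ol, 11 trimethyl orthoacetate
Product: 13 methyl 5-methylhex-4-enoate, via mixed ketene acetal 12 (not isolated)
Conditions: EtCO2H (cat.), 120 °C, MeOH distilled off
Reagents that add atoms: none
Why: Johnson–Claisen rearrangement: acid-catalysed exchange gives ketene acetal 12, whose [3,3]-sigmatropic shift through a chair transition state moves the allyl unit to carbon and gives the γ,δ-unsaturated ester with the trisubstituted double bond.

Step 7
Reactants: 9 1-(dimethylamino)-4-[(dimethylamino)methylidene]-2-[2,4-bis(methoxymethoxy)phenoxy]-9-methyldeca-1,8-diene-3,5-dione, 13 methyl 5-methylhex-4-enoate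
Product: 16 3-[2,4-bis(methoxymethoxy)phenoxy]-7-hydroxy-6,8-bis(3-methylbut-2-en-1-yl)-4H-chromen-4-one, via alkylidene keto ester 14 (not isolated), via hydroxyaryl enaminone 15 (not isolated)
Conditions: 13 (1.3 equiv), LiN(i-Pr)2 (1.3 equiv), THF, −78 °C; then 9, −78 → 0 °C; then KOt-Bu (2.5 equiv), t-BuOH, 60 °C; then AcOH, 60 °C
Reagents that add atoms: none
Why: The lithium enolate of 13 adds through its α-carbon to the aminomethylidene carbon of 9, the one acceptor carbon activated by two carbonyl groups, and dimethylamide leaves, so that the C5–C6 bond is formed and 14 is present as its delocalised anion (Michael addition–elimination). Under the equilibrating KOt-Bu/t-BuOH conditions the small share of enolate at the methylene that becomes C8, the only other enolisable carbon, attacks the ester carbonyl (C7) of the C6-protonated tautomer in a Dieckmann-type Claisen condensation, a 6-(enolendo)-exo-trig closure of ring A that enolisation to the resorcinol dianion of 15 makes irreversible. No oxidant is needed, because C5 enters at the formyl and C7 at the carboxyl oxidation level. On acidification the C8a hydroxyl of 15 adds to C2 and expels the second dimethylamine, a 6-endo-trig addition–elimination that closes ring C. The closest known reaction types are the Michael–Dieckmann benzannulations of 1,3-dicarbonyl compounds with alkoxymethylene or acetylenic esters that lead to resorcinols and orsellinates, and the acid-induced cyclisation of 2-hydroxyaryl enaminones to chromones. The orientation is fixed by polarity and not by a directing group: the nucleophilic α-carbon of 13 can bond only to the electrophilic C5 and its carbonyl only to the nucleophilic C8, so that the C7 hydroxyl must lie between the two prenyl-bearing carbons. The enaminone at C3 serves twice, as the masked C2 aldehyde of ring C and as a block on the one methylene that could otherwise close a different six-membered ring onto C7; O-acylation to a 2-pyranone is reversible under alkoxide and drains into the aromatic product. The stereocentre of 14 is transient, and only the C8a hydroxyl, not the C7 hydroxyl para to the ketone, can reach C2.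

Step 8
Reactants: 16 3-[2,4-bis(methoxymethoxy)phenoxy]-7-hydroxy-6,8-bis(3-methylbut-2-en-1-yl)-4H-chromen-4-one
Product: 17 eryvarin F, 3-(2,4-dihydroxyphenoxy)-7-hydroxy-6,8-bis(3-methylbut-2-en-1-yl)-4H-chromen-4-one
Conditions: HCl (3 M aq.), MeOH, THF, 40 °C
Reagents that add atoms: none
Why: Acid-catalysed acetal exchange with methanol frees the two ring B hydroxyls while dimethoxymethane leaves. Dilute acid, moderate temperature and short reaction time are chosen because the C7 hydroxyl could add to a protonated prenyl double bond.

## Compound list

1 | 2,4-dihydroxybenzaldehyde | O=Cc1ccc(O)cc1O | starting material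
2 | 2,4-bis(methoxymethoxy)benzaldehyde | COCOc1ccc(C=O)c(OCOC)c1 | intermediate
3 | 2,4-bis(methoxymethoxy)phenyl formate (formed in the flask, not isolated) | COCOc1ccc(OC=O)c(OCOC)c1 | intermediate
4 | 2,4-bis(methoxymethoxy)phenol | COCOc1ccc(O)c(OCOC)c1 | intermediate
5 | methyl bromoacetate | COC(=O)CBr | starting material
6 | methyl 2-[2,4-bis(methoxymethoxy)phenoxy]acetate | COC(=O)COc1ccc(OCOC)cc1OCOC | intermediate
7 | 6-methylhept-5-en-2-one | CC(=O)CCC=C(C)C | starting material
8 | 1-[2,4-bis(methoxymethoxy)phenoxy]-8-methylnon-7-ene-2,4-dione | COCOc1ccc(OCC(=O)CC(=O)CCC=C(C)C)c(OCOC)c1 | intermediate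
9 | 1-(dimethylamino)-4-[(dimethylamino)methylidene]-2-[2,4-bis(methoxymethoxy)phenoxy]-9-methyldeca-1,8-diene-3,5-dione | CN(C)C=C(Oc1ccc(OCOC)cc1OCOC)C(=O)C(=CN(C)C)C(=O)CCC=C(C)C | intermediate
10 | 2-methylbut-3-en-2-ol | CC(C)(O)C=C | starting material
11 | trimethyl orthoacetate | CC(OC)(OC)OC | starting material
12 | 3-[(1-methoxyethenyl)oxy]-3-methylbut-1-ene, the mixed ketene acetal (formed in the flask, not isolated) | C=C(OC)OC(C)(C)C=C | intermediate
13 | methyl 5-methylhex-4-enoate | COC(=O)CCC=C(C)C | intermediate
14 | methyl 4-{3-(dimethylamino)-2-[2,4-bis(methoxymethoxy)phenoxy]prop-2-enoyl}-9-methyl-2-(3-methylbut-2-en-1-yl)-5-oxodeca-3,8-dienoate (racemic, present as its delocalised anion, not isolated) | COC(=O)C(CC=C(C)C)C=C(C(=O)CCC=C(C)C)C(=O)C(Oc1ccc(OCOC)cc1OCOC)=CN(C)C | intermediate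
15 | 3-(dimethylamino)-1-[2,4-dihydroxy-3,5-bis(3-methylbut-2-en-1-yl)phenyl]-2-[2,4-bis(methoxymethoxy)phenoxy]prop-2-en-1-one (formed in the flask, not isolated) | CN(C)C=C(Oc1ccc(OCOC)cc1OCOC)C(=O)c1cc(CC=C(C)C)c(O)c(CC=C(C)C)c1O | intermediate
16 | 3-[2,4-bis(methoxymethoxy)phenoxy]-7-hydroxy-6,8-bis(3-methylbut-2-en-1-yl)-4H-chromen-4-one | CC(C)=CCc1cc2c(=O)c(Oc3ccc(OCOC)cc3OCOC)coc2c(CC=C(C)C)c1O | intermediate
17 | eryvarin F, 3-(2,4-dihydroxyphenoxy)-7-hydroxy-6,8-bis(3-methylbut-2-en-1-yl)-4H-chromen-4-one | CC(C)=CCc1cc2c(=O)c(Oc3ccc(O)cc3O)coc2c(CC=C(C)C)c1O | target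

## Step count and least certain steps

Total step count: 8. Longest linear sequence: 7 steps (steps 1, 2, 3, 4, 5, 7, 8); step 6 is a one-step side branch.

**Step 7 (key step).** Two things are most likely to go wrong.

- The ester enolate may act as a base towards the C8 methylene of 9 instead of adding to the aminomethylidene carbon.
- After the addition, ring closure may be slow, because the enolate needed for the Dieckmann step is a minor tautomer beside the much more stable delocalised anion of 14. Slow closure would open the way to cyclisation of the ester α-carbon onto C2 (a blocked cyclohexadienone), to irreversible O-cyclisation, and to cleavage of the diketone by alkoxide.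

The fallback gives up the folding of ring A and takes it from resorcinol chemistry. It sets out from 6 and comes back at 17.

- Ester 6 would be converted into the N-methoxy-N-methylamide F1 (MeNHOMe·HCl, i-PrMgCl, THF, −20 °C).
- Purchased 1,3-bis(methoxymethoxy)benzene F2 would be lithiated between its two acetal oxygens (n-BuLi, THF, 0 °C) and alkylated with prenyl bromide to give the 2-prenyl arene F3.
- A second directed ortho-lithiation (n-BuLi, TMEDA) and prenylation would give the 2,4-diprenyl arene F4.
- A third lithiation, at the last position ortho to an acetal oxygen, followed by addition to F1 (Weinreb ketone synthesis), would give ketone F5.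
- Me2NCH(OMe)2 would convert F5 into enaminone F6.
- HCl in methanol would remove the four acetals and close ring C to give 17.

**Step 5.** The most likely failure is loss of site selectivity in the second aminomethylenation: condensation also at the methylene that must remain free as the future C8, or incomplete reaction at the aryloxy-activated methylene, because the two positions differ only by the acidifying effect of the aryloxy group. The fallback introduces the two formyl-level carbons one at a time on substrates that offer a single reactive site each. It sets out from 4 and comes back at 9.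

- Phenol 4 would be alkylated with chloroacetone (K2CO3, acetone) to give the aryloxyacetone F7.
- Me2NCH(OMe)2 would condense at its aryloxy-activated methylene to give enaminone F8.
- The lithium enolate of F8 (LiN(i-Pr)2, THF, −78 °C, two equivalents; only the methyl group can be deprotonated) would be acylated with ester 13 in a crossed Claisen condensation to give diketone F9.
- The central methylene of F9 alone reacts with Me2NCH(OMe)2 at 25 °C to give 9.

**Step 8.** The most likely failure is acid-induced addition of the C7 hydroxyl to a protonated prenyl double bond (chroman formation), with addition of HCl or methanol to the alkenes as a slower second path. The fallback masks the participating phenol and avoids protic acid. It sets out from 16 and comes back at 17.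

- 16 would be acetylated (Ac2O, pyridine, 4-dimethylaminopyridine) to give acetate F10.
- The acetals would be cleaved with ZnBr2 and n-PrSH in CH2Cl2 at 0 °C, where the thiol captures the methoxymethyl cation, to give the diol acetate F11.
- The acetate would be removed with K2CO3 in methanol at 0 °C to give 17.

## Further compounds

F1 | step 7 | N-methoxy-N-methyl-2-[2,4-bis(methoxymethoxy)phenoxy]acetamide | CON(C)C(=O)COc1ccc(OCOC)cc1OCOC
F2 | step 7 | 1,3-bis(methoxymethoxy)benzene | COCOc1cccc(OCOC)c1
F3 | step 7 | 1,3-bis(methoxymethoxy)-2-(3-methylbut-2-en-1-yl)benzene | COCOc1cccc(OCOC)c1CC=C(C)C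
F4 | step 7 | 1,3-bis(methoxymethoxy)-2,4-bis(3-methylbut-2-en-1-yl)benzene | COCOc1ccc(CC=C(C)C)c(OCOC)c1CC=C(C)C
F5 | step 7 | 2-[2,4-bis(methoxymethoxy)phenoxy]-1-[2,4-bis(methoxymethoxy)-3,5-bis(3-methylbut-2-en-1-yl)phenyl]ethan-1-one | COCOc1ccc(OCC(=O)c2cc(CC=C(C)C)c(OCOC)c(CC=C(C)C)c2OCOC)c(OCOC)c1
F6 | step 7 | 3-(dimethylamino)-2-[2,4-bis(methoxymethoxy)phenoxy]-1-[2,4-bis(methoxymethoxy)-3,5-bis(3-methylbut-2-en-1-yl)phenyl]prop-2-en-1-one | CN(C)C=C(Oc1ccc(OCOC)cc1OCOC)C(=O)c1cc(CC=C(C)C)c(OCOC)c(CC=C(C)C)c1OCOC
F7 | step 5 | 1-[2,4-bis(methoxymethoxy)phenoxy]propan-2-one | COCOc1ccc(OCC(C)=O)c(OCOC)c1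
F8 | step 5 | 4-(dimethylamino)-3-[2,4-bis(methoxymethoxy)phenoxy]but-3-en-2-one | CC(=O)C(Oc1ccc(OCOC)cc1OCOC)=CN(C)C
F9 | step 5 | 1-(dimethylamino)-2-[2,4-bis(methoxymethoxy)phenoxy]-9-methyldeca-1,8-diene-3,5-dione | CN(C)C=C(Oc1ccc(OCOC)cc1OCOC)C(=O)CC(=O)CCC=C(C)C
F10 | step 8 | 3-[2,4-bis(methoxymethoxy)phenoxy]-6,8-bis(3-methylbut-2-en-1-yl)-4-oxo-4H-chromen-7-yl acetate | CC(=O)Oc1c(CC=C(C)C)cc2c(=O)c(Oc3ccc(OCOC)cc3OCOC)coc2c1CC=C(C)C
F11 | step 8 | 3-(2,4-dihydroxyphenoxy)-6,8-bis(3-methylbut-2-en-1-yl)-4-oxo-4H-chromen-7-yl acetate | CC(=O)Oc1c(CC=C(C)C)cc2c(=O)c(Oc3ccc(O)cc3O)coc2c1CC=C(C)C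
A1 | alternative 1 | 1-[2,4-dihydroxy-3,5-bis(3-methylbut-2-en-1-yl)phenyl]ethan-1-one | CC(=O)c1cc(CC=C(C)C)c(O)c(CC=C(C)C)c1O
A2 | alternative 1 | 2-bromo-1-[2,4-dihydroxy-3,5-bis(3-methylbut-2-en-1-yl)phenyl]ethan-1-one | O=C(CBr)c1cc(CC=C(C)C)c(O)c(CC=C(C)C)c1O
A3 | alternative 1 | 2-[2,4-bis(methoxymethoxy)phenoxy]-1-[2,4-dihydroxy-3,5-bis(3-methylbut-2-en-1-yl)phenyl]ethan-1-one | COCOc1ccc(OCC(=O)c2cc(CC=C(C)C)c(O)c(CC=C(C)C)c2O)c(OCOC)c1
A4 | alternative 2 | 4-(methoxymethoxy)-3,5-bis(3-methylbut-2-en-1-yl)-2-(trimethylsilyl)phenyl trifluoromethanesulfonate | COCOc1c(CC=C(C)C)cc(OS(=O)(=O)C(F)(F)F)c([Si](C)(C)C)c1CC=C(C)C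
A5 | alternative 2 | 4-(methoxymethoxy)-3,5-bis(3-methylbut-2-en-1-yl)-1,2-didehydrobenzene | COCOC1=C(CC=C(C)C)C#CC=C1CC=C(C)C
A6 | alternative 2 | 2-[2,4-bis(methoxymethoxy)phenoxy]acetic acid | OC(=O)COc1ccc(OCOC)cc1OCOC
A7 | alternative 2 | 2-[2,4-bis(methoxymethoxy)phenoxy]-1-[2-hydroxy-4-(methoxymethoxy)-3,5-bis(3-methylbut-2-en-1-yl)phenyl]ethan-1-one | COCOc1ccc(OCC(=O)c2cc(CC=C(C)C)c(OCOC)c(CC=C(C)C)c2O)c(OCOC)c1
A8 | alternative 2 | 2-[2,4-bis(methoxymethoxy)phenoxy]-1-[2-hydroxy-5-(methoxymethoxy)-4,6-bis(3-methylbut-2-en-1-yl)phenyl]ethan-1-one | COCOc1ccc(OCC(=O)c2c(O)cc(CC=C(C)C)c(OCOC)c2CC=C(C)C)c(OCOC)c1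
A9 | alternative 3 | 3,7-dihydroxy-6,8-bis(3-methylbut-2-en-1-yl)-4H-chromen-4-one | CC(C)=CCc1cc2c(=O)c(O)coc2c(CC=C(C)C)c1O
A10 | alternative 3 | [2,4-bis(methoxymethoxy)phenyl]boronic acid | COCOc1ccc(B(O)O)c(OCOC)c1
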